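**Retrosynthetic overview**
- Target: fisetinidol-(4α→6)-leucofisetinidin. Upper unit = rings A (benzo), C (pyran), B (catechol); lower unit = rings D (benzo), F (pyran), E (catechol).
- Feature the strategy rests on: upper C4 is a diarylmethine CH bonded to C4a of ring A and to C6 of ring D, with the C3–OH and the C2 catechol ring trans,trans to it. C4 is therefore treated as the β-carbon of an acyclic enone whose carbonyl carbon later becomes C2.
- Disconnections: lower C4–OH ⇒ ketone (fustin level); upper C3–O and O1–C2 ⇒ 4H-chromene ⇒ keto phenol; C4–C6(D) ⇒ C6 boronate of tri-O-benzyl-(2R,3R)-fustin + retro-chalcone (aldol of a ring A aldehyde with a ring B acetophenone).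
- Ring order: rings D, F and E arrive intact with fustin; rings A and B are bought as arenes; ring C is closed after the C–C bond by cyclodehydration and then saturated by hydroboration; the lower carbonyl is reduced last.

Key step: step 8

Assumption: (2R,3R)-fustin is taken to be purchasable as the single enantiomer; if only racemate is on offer, its tribenzyl ether 2 would be resolved on a chiral stationary phase.
Remark on descriptors: the upper diarylmethine carbon is labelled S while ring D carries a 7-O-benzyl group (compounds 11, 13, 15, 16) and R once the phenols are free (17, 18), because the ring priorities swap; the geometry is the same throughout.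

**Route**

Step 1
Reactants: 1 (2R,3R)-fustin
Product: 2 7,3',4'-tri-O-benzylfustin
Conditions: BnBr (3.3 equiv), K2CO3 (3.5 equiv), DMF, rt, N2
Reagents that add atoms: benzyl bromide, BrCc1ccccc1
Why: Williamson etherification; carbonate ionises only the three phenols (the aliphatic 3-OH stays free), and at room temperature the trans-dihydroflavonol should not open or epimerise.

Step 2
Reactants: 2 7,3',4'-tri-O-benzylfustin
Product: 3 6-bromo-7,3',4'-tri-O-benzylfustin
Conditions: NBS (1.02 equiv), MeCN, −10 °C to rt, dark
Reagents that add atoms: N-bromosuccinimide, O=C1CCC(=O)N1Br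
Why: Electrophilic aromatic bromination; C6 of ring D is para to O1, ortho to the 7-benzyloxy group and only meta to the carbonyl, whereas C8 is flanked by two oxygens and each position of ring E has a single oxygen donor, so one equivalent of NBS should brominate C6 first.

Step 3
Reactants: 3 6-bromo-7,3',4'-tri-O-benzylfustin
Product: 4 6-(pinacolboryl)-7,3',4'-tri-O-benzylfustin
Conditions: B2pin2 (1.3 equiv), PdCl2(dppf) (5 mol %, divalent palladium precatalyst), KOAc (3 equiv), dioxane, 85 °C, Ar
Reagents that add atoms: bis(pinacolato)diboron, CC1(C)OB(OC1(C)C)B1OC(C)(C)C(C)(C)O1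
Why: Miyaura borylation; zerovalent palladium formed in the flask inserts into the C–Br bond, acetate-assisted transmetalation with B2pin2 and reductive elimination give the aryl boronate, and KOAc is too weak a base to enolise or open the dihydroflavonol.

Step 4
Reactants: 5 2,4-dihydroxybenzaldehyde
Product: 6 4-benzyloxy-2-hydroxybenzaldehyde
Conditions: BnBr (1.05 equiv), NaHCO3 (1.2 equiv), MeCN, 80 °C
Reagents that add atoms: benzyl bromide, BrCc1ccccc1
Why: Williamson etherification under weak base; the 4-OH (para to the formyl group, more acidic, not hydrogen-bonded) is alkylated while the 2-OH stays locked in its hydrogen bond to the aldehyde.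

Step 5
Reactants: 6 4-benzyloxy-2-hydroxybenzaldehyde
Product: 7 4-benzyloxy-2-(methoxymethoxy)benzaldehyde
Conditions: MOMCl (2 equiv), i-Pr2NEt (3 equiv), CH2Cl2, 0 °C to rt
Reagents that add atoms: chloromethyl methyl ether, COCCl
Why: MOM ether formation by alkylation of the phenol with the chloromethyl ether and a hindered amine base; the acetal is stable to the bases of steps 7 and 8 and is released by acid in step 9.

Step 6
Reactants: 8 3,4-dihydroxyacetophenone
Product: 9 3,4-bis(benzyloxy)acetophenone
Conditions: BnBr (2.3 equiv), K2CO3 (3 equiv), DMF, 60 °C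
Reagents that add atoms: benzyl bromide, BrCc1ccccc1
Why: Williamson etherification of both catechol hydroxyls.

Step 7
Reactants: 7 4-benzyloxy-2-(methoxymethoxy)benzaldehyde + 9 3,4-bis(benzyloxy)acetophenone
Product: 10 (E)-3-[4-benzyloxy-2-(methoxymethoxy)phenyl]-1-[3,4-bis(benzyloxy)phenyl]prop-2-en-1-one
Conditions: KOH (40 % aq.), EtOH/THF, rt
Reagents that add atoms: none
Why: Claisen–Schmidt condensation; the acetophenone enolate adds to the non-enolisable aldehyde and the aldol dehydrates by E1cB to the conjugated (E)-enone, benzyl and MOM ethers being inert to hydroxide.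

Step 8
Reactants: 4 6-(pinacolboryl)-7,3',4'-tri-O-benzylfustin + 10 (E)-enone (1.3 equiv)
Product: 11 β,β-diaryl ketone with the interflavan C–C bond (new diarylmethine centre S)
Conditions: [RhCl(C2H4)2]2 (2.5 mol %), Ph-bod* (2,5-diphenylbicyclo[2.2.2]octa-2,5-diene, the antipode that gives Si-face attack; 5.5 mol %), KOH (0.2 equiv, 1 M aq.), dioxane/H2O 10:1, 40 °C, Ar
Reagents that add atoms: none
Why: The aryl group passes from boron to a hydroxo complex of monovalent rhodium, the enone coordinates and inserts into the Rh–aryl bond with the aryl delivered to the β-carbon, and water protonates the resulting rhodium oxa-allyl enolate to regenerate Rh–OH. The closest known reaction type is the Hayashi–Miyaura asymmetric 1,4-addition of arylboron reagents to chalcone-type β-aryl enones with chiral diene ligands. No ring is closed in this step; it forms only the bond between the future upper C4 and C6 of ring D. The new stereocentre is set by the C2-symmetric diene on rhodium, which should expose the Si face of the β-carbon (ring A aryl > Cα > H); both antipodes of the ligand exist, so the sense can be fixed on a model arylation, and the remote fustin stereocentres are too far away to compete. Site selectivity is fixed by the position of boron (C6, no C8 isomer), and no C4 cation is ever generated, so no oligomerisation is possible. The dihydroflavonol carbonyl is not an acceptor for aryl–rhodium, and the substoichiometric base at 40 °C is intended to spare ring F from base-induced opening; any protodeboronated material is 2 and can be recycled.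

Step 9
Reactants: 11 β,β-diaryl ketone
Product: 13 4-aryl-flav-2-ene (2,4-diaryl-4H-chromene; C4 S), via phenol ketone 12 (not isolated)
Conditions: p-TsOH·H2O (0.2 equiv), MeOH/CH2Cl2 1:1, 40 °C; then solvent switch to toluene, 4 Å MS, 70 °C, Ar; Et3N quench
Reagents that add atoms: none
Why: Acid-catalysed acetal cleavage frees the ring A phenol, which adds to the ketone (6-exo hemiketal formation) and loses water to the conjugated 2-aryl enol ether (cyclodehydration); the C4 stereocentre is not touched and exclusion of air prevents oxidation of the 4H-chromene to a flavylium salt.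

Step 10
Reactants: 13 4-aryl-flav-2-ene
Product: 15 hexa-O-benzyl fisetinidol-(4α→6)-leucofisetinidin (lower C4 epimers), via alkylborane 14 (not isolated)
Conditions: BH3·SMe2 (5 equiv), THF, 0 °C to rt; then 3 M NaOH, 30 % H2O2, 0 °C to rt
Reagents that add atoms: hydrogen peroxide, OO; borane–dimethyl sulfide, C[S+](C)[BH3-] (its boron stays only in intermediate 14)
Why: Hydroboration–oxidation; borane adds syn across the C2=C3 enol ether with boron at C3 (β to O1) on the face opposite the pseudo-axial C4 aryl, and oxidation with retention places the C3–OH trans to both the C4 aryl and the C2 aryl, which sets upper C2 and C3, while the lower ketone is reduced unselectively in the same flask.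

Step 11
Reactants: 15 hexa-O-benzyl fisetinidol-(4α→6)-leucofisetinidin (lower C4 epimers)
Product: 16 hexa-O-benzyl fisetinidol-(4α→6)-fustin
Conditions: activated MnO2 (20 equiv), CH2Cl2, rt
Reagents that add atoms: none
Why: Chemoselective benzylic oxidation; MnO2 should oxidise only the carbinol benzylic to the electron-rich ring D and leave the two non-benzylic secondary alcohols, and both C4 epimers converge on one ketone.

Step 12
Reactants: 16 hexa-O-benzyl fisetinidol-(4α→6)-fustin
Product: 17 fisetinidol-(4α→6)-fustin
Conditions: H2 (1 atm), Pd(OH)2/C (20 wt %), THF/MeOH 1:1, rt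
Reagents that add atoms: none
Why: Catalytic hydrogenolysis of the six aryl benzyl ethers; at one atmosphere the vinylogous-ester-like C4 carbonyl, the O1–C2 bonds and the interflavan bond should survive, which is why the lower unit is kept at the ketone level here (a benzylic C4 carbinol would be at risk).

Step 13
Reactants: 17 fisetinidol-(4α→6)-fustin
Product: 18 fisetinidol-(4α→6)-leucofisetinidin (target)
Conditions: NaBH4 (6 equiv), EtOH, 0 °C to rt, N2; aq. NaH2PO4 to pH 6; Sephadex LH-20 (EtOH)
Reagents that add atoms: none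
Why: Borohydride reduction of a free-phenolic 2,3-trans-dihydroflavonol; hydride enters axially on the half-chair that holds the C2 aryl and C3–OH equatorial, giving the equatorial C4 carbinol trans to the C3–OH (lower 4R), the known preference of dihydroflavonols, and the near-neutral work-up protects the acid-labile benzylic carbinol.

**Compound list**
1 | (2R,3R)-fustin, (2R,3R)-2-(3,4-dihydroxyphenyl)-3,7-dihydroxychroman-4-one | O=C1c2ccc(O)cc2O[C@H](c2ccc(O)c(O)c2)[C@H]1O | starting material
2 | 7,3',4'-tri-O-benzylfustin, (2R,3R)-7-benzyloxy-2-[3,4-bis(benzyloxy)phenyl]-3-hydroxychroman-4-one | O=C1c2ccc(OCc3ccccc3)cc2O[C@H](c2ccc(OCc3ccccc3)c(OCc3ccccc3)c2)[C@H]1O | intermediate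
3 | (2R,3R)-6-bromo-7-benzyloxy-2-[3,4-bis(benzyloxy)phenyl]-3-hydroxychroman-4-one | O=C1c2cc(Br)c(OCc3ccccc3)cc2O[C@H](c2ccc(OCc3ccccc3)c(OCc3ccccc3)c2)[C@H]1O | intermediate
4 | (2R,3R)-7-benzyloxy-2-[3,4-bis(benzyloxy)phenyl]-3-hydroxy-6-(4,4,5,5-tetramethyl-1,3,2-dioxaborolan-2-yl)chroman-4-one | O=C1c2cc(B3OC(C)(C)C(C)(C)O3)c(OCc3ccccc3)cc2O[C@H](c2ccc(OCc3ccccc3)c(OCc3ccccc3)c2)[C@H]1O | intermediate
5 | 2,4-dihydroxybenzaldehyde | O=Cc1ccc(O)cc1O | starting material
6 | 4-benzyloxy-2-hydroxybenzaldehyde | O=Cc1ccc(OCc2ccccc2)cc1O | intermediate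
7 | 4-benzyloxy-2-(methoxymethoxy)benzaldehyde | O=Cc1ccc(OCc2ccccc2)cc1OCOC | intermediate
8 | 3,4-dihydroxyacetophenone | CC(=O)c1ccc(O)c(O)c1 | starting material
9 | 3,4-bis(benzyloxy)acetophenone | CC(=O)c1ccc(OCc2ccccc2)c(OCc2ccccc2)c1 | intermediate
10 | (E)-3-[4-benzyloxy-2-(methoxymethoxy)phenyl]-1-[3,4-bis(benzyloxy)phenyl]prop-2-en-1-one (retro-chalcone, ring A on the β-carbon) | COCOc1cc(OCc2ccccc2)ccc1/C=C/C(=O)c1ccc(OCc2ccccc2)c(OCc2ccccc2)c1 | intermediate
11 | β,β-diaryl ketone: tri-O-benzylfustin bearing at C6 the (1S)-1-[4-benzyloxy-2-(methoxymethoxy)phenyl]-3-[3,4-bis(benzyloxy)phenyl]-3-oxopropyl group | COCOc1cc(OCc2ccccc2)ccc1[C@H](CC(=O)c1ccc(OCc2ccccc2)c(OCc2ccccc2)c1)c1cc2c(cc1OCc1ccccc1)O[C@H](c1ccc(OCc3ccccc3)c(OCc3ccccc3)c1)[C@@H](O)C2=O | intermediate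
12 | phenol ketone: 11 with the MOM group removed (free 2-hydroxyl on ring A); not isolated | Oc1cc(OCc2ccccc2)ccc1[C@H](CC(=O)c1ccc(OCc2ccccc2)c(OCc2ccccc2)c1)c1cc2c(cc1OCc1ccccc1)O[C@H](c1ccc(OCc3ccccc3)c(OCc3ccccc3)c1)[C@@H](O)C2=O | intermediate
13 | 4-aryl-flav-2-ene: tri-O-benzylfustin bearing at C6 the (4S)-7-benzyloxy-2-[3,4-bis(benzyloxy)phenyl]-4H-chromen-4-yl group | c1ccccc1COc1ccc2c(c1)OC(c1ccc(OCc3ccccc3)c(OCc3ccccc3)c1)=C[C@@H]2c1cc2c(cc1OCc1ccccc1)O[C@H](c1ccc(OCc3ccccc3)c(OCc3ccccc3)c1)[C@@H](O)C2=O | intermediate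
14 | alkylborane: upper flavan with boron at C3 (C2–H and C3–B syn, both anti to the C4 aryl), lower C4 ketone already reduced; drawn in its simplest RBH2 form; not isolated | c1ccccc1COc1ccc2c(c1)O[C@H](c1ccc(OCc3ccccc3)c(OCc3ccccc3)c1)[C@@H](B)[C@@H]2c1cc2c(cc1OCc1ccccc1)O[C@H](c1ccc(OCc3ccccc3)c(OCc3ccccc3)c1)[C@@H](O)C2O | intermediate
15 | hexa-O-benzyl fisetinidol-(4α→6)-leucofisetinidin: upper (2R,3S,4S) 2,3-trans-3,4-trans, lower (2R,3S) with the C4 carbinol as an epimer mixture | c1ccccc1COc1ccc2c(c1)O[C@H](c1ccc(OCc3ccccc3)c(OCc3ccccc3)c1)[C@@H](O)[C@@H]2c1cc2c(cc1OCc1ccccc1)O[C@H](c1ccc(OCc3ccccc3)c(OCc3ccccc3)c1)[C@@H](O)C2O | intermediate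
16 | hexa-O-benzyl fisetinidol-(4α→6)-fustin: upper (2R,3S,4S), lower (2R,3R) | c1ccccc1COc1ccc2c(c1)O[C@H](c1ccc(OCc3ccccc3)c(OCc3ccccc3)c1)[C@@H](O)[C@@H]2c1cc2c(cc1OCc1ccccc1)O[C@H](c1ccc(OCc3ccccc3)c(OCc3ccccc3)c1)[C@@H](O)C2=O | intermediate
17 | fisetinidol-(4α→6)-fustin: upper (2R,3S,4R), lower (2R,3R) | Oc1ccc2c(c1)O[C@H](c1ccc(O)c(O)c1)[C@@H](O)[C@@H]2c1cc2c(cc1O)O[C@H](c1ccc(O)c(O)c1)[C@@H](O)C2=O | intermediate
18 | fisetinidol-(4α→6)-leucofisetinidin: upper (2R,3S,4R), lower (2R,3S,4R) | Oc1ccc2c(c1)O[C@H](c1ccc(O)c(O)c1)[C@@H](O)[C@@H]2c1cc2c(cc1O)O[C@H](c1ccc(O)c(O)c1)[C@@H](O)[C@@H]2O | target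

**Totals**
Total step count: 13.
Longest linear sequence: 9 steps (1 → 2 → 3 → 4 → 11 → 13 → 15 → 16 → 17 → 18; the sequence from 5 is equally long).

**Steps most likely to fail**

1. Step 8 (rhodium-catalysed 1,4-addition). What may go wrong: protodeboronation of the hindered, electron-rich boronate outrunning transmetalation, base-induced opening or epimerisation of ring F, or poor facial selectivity with two ortho-alkoxy groups flanking the new bond. Fallback: the boron partner is given up. The fallback sets out from bromide 3 and enone 10, which are joined by a palladium-catalysed reductive Heck reaction (Pd(OAc)2, P(t-Bu)3·HBF4, HCO2Na, DMF, 80 °C). Zerovalent palladium inserts into the C–Br bond, the aryl adds to the β-carbon and formate reduces the palladium enolate. No facial control is expected, so ketone 11 would be accompanied by its epimer at the diarylmethine carbon, the epi-ketone F1. The fustin unit makes the two diastereomers, which are to be separated by chromatography, and the route is rejoined at 11.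

2. Step 10 (hydroboration–oxidation). What may go wrong: sluggish addition to the hindered trisubstituted enol ether, insufficient face selectivity, or ring opening of the β-alkoxy borane. Fallback: from 13, dihydroxylation with OsO4 (cat.)/NMO in acetone/H2O at 0 °C should add both oxygens anti to the C4 aryl and give the 2-hydroxy hemiketal diol F2. Ionic reduction of F2 with Et3SiH and BF3·OEt2 in CH2Cl2 at −40 °C goes through the 2-aryl oxocarbenium ion. Hydride entering anti to the pseudo-axial C4 aryl would give the 2,4-cis, 2,3-trans flavan-3-ol; the sense of hydride delivery must be checked, since attack anti to the C3–OH would give the 2,3-cis epimer instead. The lower ketone is never reduced, so this comes back to the route at 16 and also removes the need for step 11.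

3. Step 2 (bromination). What may go wrong: competing bromination of ring E or at C8, or oxidation of the α-ketol through its enol. Fallback: from 2, the carbonyl is removed first so that ring D becomes a plain resorcinol diether, far more nucleophilic than ring E. NaBH4 in THF/MeOH at 0 °C gives the 2,3-trans-3,4-trans diol, tri-O-benzyl-leucofisetinidin F3. NBS with NaHCO3 in DMF at −20 °C gives the 6-bromo diol F4. Activated MnO2 in CH2Cl2 then restores the benzylic ketone, and the route is rejoined at 3.

**Further compounds**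
F1 | step 8 | epi-ketone, the epimer of 11 at the diarylmethine carbon (R) | COCOc1cc(OCc2ccccc2)ccc1[C@@H](CC(=O)c1ccc(OCc2ccccc2)c(OCc2ccccc2)c1)c1cc2c(cc1OCc1ccccc1)O[C@H](c1ccc(OCc3ccccc3)c(OCc3ccccc3)c1)[C@@H](O)C2=O
F2 | step 10 | 2-hydroxy hemiketal diol (upper 2,3-cis-diol, both hydroxyls anti to the C4 aryl; lower unit unchanged) | c1ccccc1COc1ccc2c(c1)O[C@](O)(c1ccc(OCc3ccccc3)c(OCc3ccccc3)c1)[C@@H](O)[C@@H]2c1cc2c(cc1OCc1ccccc1)O[C@H](c1ccc(OCc3ccccc3)c(OCc3ccccc3)c1)[C@@H](O)C2=O
F3 | step 2 | tri-O-benzyl-leucofisetinidin, (2R,3S,4R)-7-benzyloxy-2-[3,4-bis(benzyloxy)phenyl]chroman-3,4-diol | c1ccccc1COc1ccc2c(c1)O[C@H](c1ccc(OCc3ccccc3)c(OCc3ccccc3)c1)[C@@H](O)[C@@H]2O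
F4 | step 2 | 6-bromo diol, (2R,3S,4R)-6-bromo-7-benzyloxy-2-[3,4-bis(benzyloxy)phenyl]chroman-3,4-diol | c1ccccc1COc1c(Br)cc2c(c1)O[C@H](c1ccc(OCc3ccccc3)c(OCc3ccccc3)c1)[C@@H](O)[C@@H]2O
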